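Start with a subtraction, the easiest step on the board. Here X is fed at a steady rate into a stirred flask of E, the catalyst Z and J, and Q forms.

the same everywhere: X 1.5 M (fed, over 2.5 d); Z 54 mM; J 41 mM

|  | E | remark | time |
|---|---|---|---|
| alpha | 1.58 M | the very flask that is asked about, followed so far; the fed solution adds 0.25 times the starting volume |  |
| theta | 2.4 M | run made earlier; the fed solution adds 0.25 times the starting volume |  |
| flask | 1.58 M | the fed solution adds 0.25 times the starting volume | 2.5 d |

- alpha (time / h: Q / %, X / %): 2.50: 1.2, 3.3; 6.00: 2.4, 7.1; 12.0: 7.9, 11.7; 20.0: 16.2, 16.8
- theta (time / h: Q / %, X / %): 2.00: 0.6, 2.6; 4.00: 1.3, 4.7; 10.0: 6.7, 9.9; 25.0: 24.7, 17.2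

(each reading ± 0.3 percentage points)

- amounts are per litre of the starting volume; all of the dose is in the solution fed
- the analysis behind the earlier runs scatters by 0.3 percentage points, standard deviation
- a reading or a percentage of Q counts all its forms, free or not
- the reaction counts as stopped when no species that holds the X changes by six tenths of a point or more over the second half of the time
- percentages count the whole charge, also what has not yet gone in

* why nothing more happens at 2.5 d, or that something still does (no working catalyst is left / it is still moving / E has run out first / all of X has reacted)
* amount of Q at 2.5 d, in percent of the X charged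
* amount of Q if the flask were left three thousand times as long, in percent of the X charged

Two numbers seem at odds in this flask: J is 2.73 % of the X charged, a trace, yet it equals 75.9 % of the Z. Clear this up with an assumption of my own, which the runs cannot test because they hold the same c(J): let J bind Z one to one, and count that fast step as finished at the start. Then c(Z) minus c(J) leaves 13.0 mM; call this charge of Z less its poison the live catalyst. So J is small against X, but it leaves a quarter of the Z at work. Divide the gain of Q per hour between the last two alpha readings by the live catalyst, and the turnover reads 1.20 h⁻¹. The feed ends at the asked time, so I expect this flask still to be moving.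

The forecast gives it is still moving, Q 57 % at that time and 85 % in the long run. Of the falling rate it says “these data can't separate them”. Its 57 % is what a straight line through the last two alpha readings gives.

The flask gives it is still moving, Q 50.9 %, and 65.8 % when left long.

    E + Z → G (k = 3.60 M⁻¹ h⁻¹)
    X + G → D (k = 9.30 M⁻¹ h⁻¹)
    D → Z + Q (k = 66.0 h⁻¹)
    Z + J → Ej (k = 390 M⁻¹ h⁻¹)
    X + Q → Wa (k = 0.0230 M⁻¹ h⁻¹)
    E + Q ⇌ Gu, settled at all times (K = 6.60 M⁻¹)

In this flask at 2.50 d, with J at 0 %, Ej holds 75.9 % of the catalyst, and Z, G and D together hold 24.1 %, the live share of 24.1 %. At 1.20 d the passing of X and G into D uses X at 39 times the rate of the passing of X and Q into Wa, yet at 25.0 d the flask stands at Q 65.8 % and Wa 34.2 %.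

Now take the neighbour flask with 0.070 M of J: its J exceeds that of this flask by more than the live catalyst, so the same subtraction leaves no live catalyst and a surplus of 16.0 mM of J, which is 22.9 % of its charge. Computed at 2.50 d, that flask holds J 22.9 %, Ej 100 % and Q 1.30 %.

(The runs come from a simulation for substances that don't exist, and the scatter is random.)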